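The leftover is the first entry in these books: the starting material still unbound when the clock stops, with everything else in the flask being the rest of that charge, divided.

- Tuesday's: starting material 1.5 M; activator 1.30 equiv; time 25 s
- Monday's: starting material 1.5 M; activator 1.70 equiv; time 25 s

    ring ⇌ isomer of the product (K1 = 5.1, k1 = 0.17 s⁻¹)
    starting material + activated form → open dimer (k2 = 0.15 M⁻¹ s⁻¹)
    crystals ⇌ ring, rate k3*(cs3 - [ring]) while solid is left; crystals form when [ring] > cs3 (cs3 = 0.71 M, k3 = 0.91 s⁻¹)
    starting material + activator → activated form (k4 = 0.019 M⁻¹ s⁻¹)
    activated form ⇌ ring (K5 = 23, k5 = 0.25 s⁻¹)

- in percentages every species weighs as the starting material in it: one open dimer counts as two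
- for ring the crystals are counted in
- as a solid, counted per litre of solution: crystals
- run time (Tuesday's): 25 s

- which of these there is most of at the end, counted by the starting material in it, Tuesday's (isomer of the product / ring / starting material / open dimer)
- which of these there is most of at the end, counted by the starting material in it, Monday's (isomer of the product / ring / starting material / open dimer)
- how much there is at the end of the one of these that leads, in percent of the starting material charged: Tuesday's
- how much there is at the end of the one of these that leads, in percent of the starting material charged: Monday's

Starting material is the limiting reagent: Tuesday's activator stands at 1.95 M, more than the 1.5 M of starting material, and Monday's at 2.55 M. The reckoning here holds c(activator) at its charge, which makes activation pseudo-first-order, with rate constants 0.0370 s⁻¹ on Tuesday's and 0.0484 s⁻¹ on Monday's. Activator in fact falls, while capture takes extra starting material, and the reckoning lets these two errors pull against each other. Tuesday's leftover comes to 39.6%, Monday's to 29.8%.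

The second entry is a fork. Each activated form either closes to ring or is captured by starting material, and a capture takes two units of starting material into open dimer. The fork ratio, a selectivity factor, is the starting material taken by capture per starting material taken by closure at the charged concentration, 1.80; it scales with c(starting material). At the mean of charge and leftover, 1.05 M on Tuesday's, the ring side receives 26.8% and open dimer 33.6%. On Monday's the mean is 0.973 M, the ring side receives 32.4%, and open dimer 37.8%.

The last entry is the ring side, which ring and isomer of the product share, so this reckoning credits each of them with at most that whole entry and needs no split. The books close with starting material ahead on Tuesday's and open dimer ahead on Monday's.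

The forecast names starting material at 37.7% on Tuesday's and open dimer at 34.5% on Monday's, stepping the rates by hand and stating “Crystals never form”. It has the same leaders, with figures lower than those reckoned here .

The simulation gives starting material at 37.6% on Tuesday's. On Monday's it gives open dimer at 35.4%. Tuesday's lead is narrow in time: starting material and open dimer hold equal shares at 28.3 s, against the reading at 25 s. The fork ratio of 1.80 serves again on a neighbour of Tuesday's charged with 0.780 equiv of activator. Its reckoned leftover is 57.4%, which sends 25.0% to open dimer, and that neighbour ends with 24.7% of open dimer.

The constants used here belong to no real substance; no experiment stands behind them.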